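1.75 min is the number we carry: the half-life of a first end group (the limiting reagent here) while second end groups stand as charged and no link comes back. We read it from the alpha run's last reading of first end groups.

| flask | first end groups | second end groups | remark | time |
|---|---|---|---|---|
| alpha | 20 mM | 22 mM | the very flask that is asked about, followed so far |  |
| flask | 20 mM | 22.0 mM |  | 3.0 min |

alpha run (percent of the first end groups charged)

| time / s | links / % | first end groups / % |
|---|---|---|
| 10.0 | 5.6 | 94.1 |
| 20.0 | 11.8 | 89.9 |
| 40.0 | 21.3 | 78.3 |
| 50.0 | 24.7 | 74.9 |

(standard deviation of a reading: 1 percentage point)

- a species is counted by the first end groups in it: one self-condensation product counts as two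
- each molecule carries two end groups: a chain counts once for every two ends that are left, dead ends included; the units are half of the end groups of the two monomers charged
- steps that have been proposed: first end groups + second end groups <-> links; 2 first end groups -> self-condensation product
- a link that another step uses up counts as cut, two dead ends; so do two ends of one kind that react with each other
- what has gone from first end groups into another species counts as reacted, even if it can come back

1. average number of monomer units in a chain (unreacted monomers counted as chains of one) at 3.0 min
2. part of the first end groups that has reacted at 3.0 min

The time asked is 1.71 of these half-lives, so a plain halving leaves 30.5 % of the first end groups. But that rests on one reading. The links at 40.0 s, a different column, give 1.73 min, so the number stands.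

The halving itself is wrong, though, since second end groups are used one for one and the clock slows. Reckoned with that:

charge ratio, second to first: 1.10

excess as a share of the second charge: 9.09 %

two raised to that share times the half-lives elapsed: 1.11

left, (ratio less one) over (ratio times that factor, less one): 44.3 %

Could first end groups be leaking into self-condensation product? At 50.0 s links and first end groups add to 99.6 %, inside the scatter.

Links coming back we cannot compute away, since the readings cover 0.83 min of 3.0 min. So we commit to about 55.7 % reacted or somewhat less. Each link removes one chain, giving 2.13 units per chain.

The forecast, a little lower than we are, says 54.5 % (49 % to 60 %) and 2.08 (1.85 to 2.2): “No clear drift appears, so the reverse step is weak”.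

    first end groups + second end groups ⇌ links (K = 1300 L mol⁻¹, k = 18.0 L mol⁻¹ min⁻¹)
    2 first end groups → self-condensation product (k = 0.0150 L mol⁻¹ min⁻¹)

The flask gives 54.8 % reacted and 2.09 units per chain. While first end groups fell to 62.4 % at 1.50 min and 45.2 % at 3.00 min, the link step ran, half its turnover done by 0.942 min. Beside it, self-condensation stayed slower: the link step's forward rate used first end groups 680 times as fast at 0.942 min, and the product reached 0.0817 %. With 88 mM of second end groups, the half-life scales to 0.437 min, and the same lines, which count the second end groups used, leave 1.97 % of the first end groups. That neighbour flask holds 3.0 % of its first end groups at 3.00 min.

Readings and results are calculated on assumed constants; the scatter is artificial.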